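**Plan**

- Retrosynthetic cuts, in order: the O3–acyl ester bond, the C7=C8 alkene (C10 ylide plus C30 aldehyde), and in ring A the bonds C1–C6 and C4–C5.
- Enabling feature: in ring A, C4–C3(O)–C2–C1(C16, C17) is the skeleton of mesityl oxide and C18–C5–C6–C7 that of ethyl acetoacetate, so the C3 oxygen and C7 stand in the 1,5-dicarbonyl relation of a Michael–aldol annulation.
- Forward: ring A is closed first; C3 is reduced, C4=C5 is moved to C5=C6, C7 becomes a phosphonium salt, the bought C30 polyenal is attached by Wittig olefination, and O3 is acylated last.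
- Stereochemistry: C3 comes from a catalyst-controlled CBS reduction of the ring enone; the racemic C6 centre disappears on conjugation; 7E comes from the Wittig step with thermal equilibration; all other alkenes arrive with the C30 aldehyde and palmitoleic acid.

Key step: step 1

Remark: carotenoid numbering is used for ring A, and the target is taken as drawn (3R, all-E polyene, 9Z acyl chain); the C3 centre is labelled S while the alkene is at C4=C5 and R once it is at C5=C6, with no change in space.

**Route**

Step 1
Reactants: 1 mesityl oxide; 2 ethyl acetoacetate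
Product: 5 racemic ethyl 2,6,6-trimethyl-4-oxocyclohex-2-ene-1-carboxylate, via Michael adduct 3 (not isolated), via aldol 4 (not isolated)
Conditions: BF3·OEt2 (0.3 equiv), neat, 0 °C to rt; aq. NaOAc; distillation
Reagents that add atoms: none
Why: BF3 turns ethyl acetoacetate into its boron-bound enol, which adds through the doubly activated carbon (future C6) to the Lewis-acid-activated β-carbon of mesityl oxide (future C1) and so forms the C1–C6 bond and the quaternary centre. The enol of the methyl ketone (future C4) then attacks the acetoacetate ketone (future C5), and loss of water leaves C4=C5 conjugated with the C3 carbonyl; the closest known reaction type is the acid-mediated Robinson (Michael–aldol) annulation. Ring A closes in a 6-(enolendo)-exo-trig aldol. The only new stereocentre, C6, forms without control and is left racemic on purpose, because step 6 removes it. The step needs regiocontrol only: one carbon between two carbonyls and one β-position fix the Michael bond, and in the aldol the β-keto ester unit enolises between its carbonyls and not at its terminal methyl, so the free methyl ketone is the nucleophile and the ester-activated C5 ketone the electrophile. An isomeric enone from the opposite aldol direction, should it form, would be removed by fractional distillation.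

Step 2
Reactants: 5 racemic ethyl 2,6,6-trimethyl-4-oxocyclohex-2-ene-1-carboxylate
Product: 6 ethyl (1RS,4S)-4-hydroxy-2,6,6-trimethylcyclohex-2-ene-1-carboxylate
Conditions: (R)-Me-CBS oxazaborolidine [(3aR)-1-methyl-3,3-diphenyltetrahydro-1H,3H-pyrrolo[1,2-c][1,3,2]oxazaborole] (0.2 equiv), catecholborane, toluene, −78 °C
Reagents that add atoms: none
Why: Corey–Bakshi–Shibata reduction, in which the ketone binds the catalyst boron on the side of its smaller C2 methylene flank, the alkenyl flank C4 acts as the large group and hydride from the nitrogen-bound borane reaches one face under catalyst control, so the (R)-catalyst should give the carbinol that is 4S here and 3R in the target in both C6 epimers.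

Step 3
Reactants: 6 ethyl (1RS,4S)-4-hydroxy-2,6,6-trimethylcyclohex-2-ene-1-carboxylate
Product: 7 ethyl (1RS,4S)-2,6,6-trimethyl-4-[(triethylsilyl)oxy]cyclohex-2-ene-1-carboxylate
Conditions: Et3SiCl, imidazole, DMF, 0 °C to rt
Reagents that add atoms: chlorotriethylsilane, CC[Si](Cl)(CC)CC
Why: Imidazole-promoted silylation of the only hydroxyl gives a triethylsilyl ether that should survive hydride, neutral oxidation and amine base and is chosen because the acidic methanol of step 7 removes it.

Step 4
Reactants: 7 ethyl (1RS,4S)-2,6,6-trimethyl-4-[(triethylsilyl)oxy]cyclohex-2-ene-1-carboxylate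
Product: 8 {(1RS,4S)-2,6,6-trimethyl-4-[(triethylsilyl)oxy]cyclohex-2-en-1-yl}methanol
Conditions: LiAlH4, Et2O, 0 °C to rt
Reagents that add atoms: none
Why: Hydride reduction of the hindered ester to the primary alcohol, to which the silyl ether and the trisubstituted alkene are inert.

Step 5
Reactants: 8 {(1RS,4S)-2,6,6-trimethyl-4-[(triethylsilyl)oxy]cyclohex-2-en-1-yl}methanol
Product: 9 (1RS,4S)-2,6,6-trimethyl-4-[(triethylsilyl)oxy]cyclohex-2-ene-1-carbaldehyde
Conditions: (n-Pr4N)[RuO4] (5 mol %), N-methylmorpholine N-oxide, 4 Å molecular sieves, CH2Cl2, rt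
Reagents that add atoms: none
Why: Ley–Griffith oxidation takes the primary alcohol to the aldehyde under neutral conditions, so the acid-sensitive allylic silyl ether should stay in place and no over-oxidation is expected.

Step 6
Reactants: 9 (1RS,4S)-2,6,6-trimethyl-4-[(triethylsilyl)oxy]cyclohex-2-ene-1-carbaldehyde
Product: 11 {(4R)-2,6,6-trimethyl-4-[(triethylsilyl)oxy]cyclohex-1-en-1-yl}methanol, via conjugated aldehyde 10 (not isolated)
Conditions: DBU (0.3 equiv), THF, rt; then MeOH, NaBH4, 0 °C
Reagents that add atoms: none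
Why: Base-catalysed conjugation through the dienolate (the α- to β-cyclocitral isomerisation) should move C4=C5 to the tetrasubstituted C5=C6 position, which removes the C6 centre and merges both epimers, and the enal is reduced at once by 1,2-hydride addition so that it is not held under base.

Step 7
Reactants: 11 {(4R)-2,6,6-trimethyl-4-[(triethylsilyl)oxy]cyclohex-1-en-1-yl}methanol
Product: 13 {[(4R)-4-hydroxy-2,6,6-trimethylcyclohex-1-en-1-yl]methyl}triphenylphosphonium bromide, via desilylated diol 12 (not isolated)
Conditions: PPh3·HBr (1.3 equiv), MeOH, rt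
Reagents that add atoms: triphenylphosphine hydrobromide, Br.c1ccc(cc1)P(c1ccccc1)c1ccccc1
Why: Acidic methanol first cleaves the triethylsilyl ether, and the primary allylic alcohol then undergoes SN1-type substitution through its allyl cation, captured by PPh3 at the primary terminus as for β-cyclogeraniol, while the now homoallylic C3 carbinol does not ionise and keeps its configuration.

Step 8
Reactants: 13 {[(4R)-4-hydroxy-2,6,6-trimethylcyclohex-1-en-1-yl]methyl}triphenylphosphonium bromide; 14 β-apo-8′-carotenal
Product: 16 (3R)-β-cryptoxanthin, via phosphonium ylide 15 (not isolated)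
Conditions: KOtBu (1.05 equiv on 13), THF, 0 °C; 14, 0 °C to rt, Ar, dark; then heptane, reflux
Reagents that add atoms: none
Why: Wittig olefination of the allylic ylide with the unhindered polyenal forms C7=C8 and completes the C40 skeleton, the 7Z isomer being so congested by the ring methyls that the E alkene should prevail and brief heating should bring residual Z isomers to the all-E polyene.

Step 9
Reactants: 16 (3R)-β-cryptoxanthin; 17 palmitoleic acid
Product: 19 (3R)-β-cryptoxanthin palmitoleate (CNP0382087.1), via O-acylisourea 18 (not isolated)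
Conditions: DCC, DMAP (0.2 equiv), CH2Cl2, rt, Ar, dark
Reagents that add atoms: none
Why: Steglich esterification acylates the secondary alcohol under neutral conditions without breaking the C3–O bond, so 3R is retained and the polyene and the 9Z alkene are untouched.

**Compound list**

1 | mesityl oxide (4-methylpent-3-en-2-one) | CC(=O)C=C(C)C | starting material
2 | ethyl acetoacetate | CCOC(=O)CC(C)=O | starting material
3 | racemic ethyl 2-acetyl-3,3-dimethyl-5-oxohexanoate (Michael adduct, not isolated) | CCOC(=O)C(C(C)=O)C(C)(C)CC(C)=O | intermediate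
4 | ethyl 2-hydroxy-2,6,6-trimethyl-4-oxocyclohexane-1-carboxylate (aldol, stereoisomer mixture, not isolated) | CCOC(=O)C1C(C)(O)CC(=O)CC1(C)C | intermediate
5 | racemic ethyl 2,6,6-trimethyl-4-oxocyclohex-2-ene-1-carboxylate | CCOC(=O)C1C(C)=CC(=O)CC1(C)C | intermediate
6 | ethyl (1RS,4S)-4-hydroxy-2,6,6-trimethylcyclohex-2-ene-1-carboxylate (both C1 epimers) | O[C@@H]1C=C(C)C(C(=O)OCC)C(C)(C)C1 | intermediate
7 | ethyl (1RS,4S)-2,6,6-trimethyl-4-[(triethylsilyl)oxy]cyclohex-2-ene-1-carboxylate | CC[Si](CC)(CC)O[C@@H]1C=C(C)C(C(=O)OCC)C(C)(C)C1 | intermediate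
8 | {(1RS,4S)-2,6,6-trimethyl-4-[(triethylsilyl)oxy]cyclohex-2-en-1-yl}methanol | CC[Si](CC)(CC)O[C@@H]1C=C(C)C(CO)C(C)(C)C1 | intermediate
9 | (1RS,4S)-2,6,6-trimethyl-4-[(triethylsilyl)oxy]cyclohex-2-ene-1-carbaldehyde | CC[Si](CC)(CC)O[C@@H]1C=C(C)C(C=O)C(C)(C)C1 | intermediate
10 | (4R)-2,6,6-trimethyl-4-[(triethylsilyl)oxy]cyclohex-1-ene-1-carbaldehyde (not isolated) | CC[Si](CC)(CC)O[C@@H]1CC(C)=C(C=O)C(C)(C)C1 | intermediate
11 | {(4R)-2,6,6-trimethyl-4-[(triethylsilyl)oxy]cyclohex-1-en-1-yl}methanol | CC[Si](CC)(CC)O[C@@H]1CC(C)=C(CO)C(C)(C)C1 | intermediate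
12 | (1R)-4-(hydroxymethyl)-3,5,5-trimethylcyclohex-3-en-1-ol (not isolated) | O[C@@H]1CC(C)=C(CO)C(C)(C)C1 | intermediate
13 | {[(4R)-4-hydroxy-2,6,6-trimethylcyclohex-1-en-1-yl]methyl}triphenylphosphonium bromide | O[C@@H]1CC(C)=C(C[P+](c2ccccc2)(c2ccccc2)c2ccccc2)C(C)(C)C1.[Br-] | intermediate
14 | β-apo-8′-carotenal (all-E) | O=C/C(C)=C/C=C/C(C)=C/C=C/C=C(C)/C=C/C=C(C)/C=C/C1=C(C)CCCC1(C)C | starting material
15 | (1R)-3,5,5-trimethyl-4-[(triphenyl-λ5-phosphanylidene)methyl]cyclohex-3-en-1-ol (ylide, not isolated) | O[C@@H]1CC(C)=C(C=P(c2ccccc2)(c2ccccc2)c2ccccc2)C(C)(C)C1 | intermediate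
16 | (3R)-β-cryptoxanthin [(3R)-β,β-caroten-3-ol, all-E] | O[C@@H]1CC(C)=C(/C=C/C(C)=C/C=C/C(C)=C/C=C/C=C(C)/C=C/C=C(C)/C=C/C2=C(C)CCCC2(C)C)C(C)(C)C1 | intermediate
17 | palmitoleic acid [(9Z)-hexadec-9-enoic acid] | CCCCCC/C=C\CCCCCCCC(=O)O | starting material
18 | N,N′-dicyclohexyl-O-[(9Z)-hexadec-9-enoyl]isourea (not isolated) | CCCCCC/C=C\CCCCCCCC(=O)OC(=NC1CCCCC1)NC1CCCCC1 | intermediate
19 | (3R)-β-cryptoxanthin palmitoleate, CNP0382087.1 | CCCCCC/C=C\CCCCCCCC(=O)O[C@@H]1CC(C)=C(/C=C/C(C)=C/C=C/C(C)=C/C=C/C=C(C)/C=C/C=C(C)/C=C/C2=C(C)CCCC2(C)C)C(C)(C)C1 | target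

**Count**

Total steps: 9. Longest linear sequence: 9 steps (1 and 2 to 19 through 5, 6, 7, 8, 9, 11, 13 and 16); 14 and 17 are bought.

**Steps most likely to fail**

Step 2. Hydride delivery may discriminate poorly between the two faces, because the alkenyl CH flank and the methylene next to the quaternary carbon differ little in size and one C6 epimer is a mismatched partner for the catalyst. This would lower the enantiomeric purity at C3 once C6 is erased. Fallback, setting out from 5: Luche reduction (NaBH4, CeCl3·7H2O, MeOH, −20 °C) would give racemic ethyl 4-hydroxy-2,6,6-trimethylcyclohex-2-ene-1-carboxylate F1 as all stereoisomers. Lipase-catalysed acylation (Burkholderia cepacia lipase, vinyl acetate, tert-butyl methyl ether) should, by the empirical size rule for secondary alcohols with the gem-dimethyl flank as the large group, esterify the 4S alcohols to ethyl (1RS,4S)-4-acetoxy-2,6,6-trimethylcyclohex-2-ene-1-carboxylate F2. After separation from the unreacted 4R alcohols, ethanolysis (K2CO3, EtOH) returns the route to 6.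

Step 6. The dienolate that carries the alkene into conjugation can also expel the silyloxy group from C3 (vinylogous β-elimination toward a cyclohexadienal), and deprotonation of the hindered C6–H may be too slow for full conversion. Fallback, setting out from 9: the silyl ether is removed (AcOH/THF/H2O, rt) to (1RS,4S)-4-hydroxy-2,6,6-trimethylcyclohex-2-ene-1-carbaldehyde F3. Methanolic KOH at 0 °C, in which the free hydroxyl is partly an alkoxide and a much poorer leaving group, should conjugate it to (4R)-4-hydroxy-2,6,6-trimethylcyclohex-1-ene-1-carbaldehyde F4, as in the base-mediated end-group isomerisation of 3-hydroxy carotenoid rings. NaBH4 in the same flask reduces F4 to the diol, where the route is rejoined at 12; the conditions of step 7 then convert 12 into 13.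

Step 8. Addition of the ylide carbon, flanked by the C1 gem-dimethyl group and the C5 methyl, to the polyenal may be slow, leaving time for base-induced decay of the polyene and for Z isomers to build up. Fallback, setting out from 11: a Mitsunobu reaction (1,3-benzothiazole-2-thiol, PPh3, diisopropyl azodicarboxylate, THF) gives 2-[({(4R)-2,6,6-trimethyl-4-[(triethylsilyl)oxy]cyclohex-1-en-1-yl}methyl)sulfanyl]-1,3-benzothiazole F5. Oxidation (H2O2, (NH4)6Mo7O24·4H2O, EtOH, 0 °C) gives 2-[({(4R)-2,6,6-trimethyl-4-[(triethylsilyl)oxy]cyclohex-1-en-1-yl}methyl)sulfonyl]-1,3-benzothiazole F6. Its anion (NaN(SiMe3)2, THF, −78 °C) should undergo Julia–Kocienski olefination with 14 to (3R)-3-[(triethylsilyl)oxy]-β,β-carotene F7, equilibrated to all-E by heating as in step 8. Bu4NF in THF then returns the route to 16.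

Further compounds
F1 | step 2 | racemic ethyl 4-hydroxy-2,6,6-trimethylcyclohex-2-ene-1-carboxylate (all stereoisomers) | CCOC(=O)C1C(C)=CC(O)CC1(C)C
F2 | step 2 | ethyl (1RS,4S)-4-acetoxy-2,6,6-trimethylcyclohex-2-ene-1-carboxylate | CC(=O)O[C@@H]1C=C(C)C(C(=O)OCC)C(C)(C)C1
F3 | step 6 | (1RS,4S)-4-hydroxy-2,6,6-trimethylcyclohex-2-ene-1-carbaldehyde | O[C@@H]1C=C(C)C(C=O)C(C)(C)C1
F4 | step 6 | (4R)-4-hydroxy-2,6,6-trimethylcyclohex-1-ene-1-carbaldehyde | O[C@@H]1CC(C)=C(C=O)C(C)(C)C1
F5 | step 8 | 2-[({(4R)-2,6,6-trimethyl-4-[(triethylsilyl)oxy]cyclohex-1-en-1-yl}methyl)sulfanyl]-1,3-benzothiazole | CC[Si](CC)(CC)O[C@@H]1CC(C)=C(CSc2nc3ccccc3s2)C(C)(C)C1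
F6 | step 8 | 2-[({(4R)-2,6,6-trimethyl-4-[(triethylsilyl)oxy]cyclohex-1-en-1-yl}methyl)sulfonyl]-1,3-benzothiazole | CC[Si](CC)(CC)O[C@@H]1CC(C)=C(CS(=O)(=O)c2nc3ccccc3s2)C(C)(C)C1
F7 | step 8 | (3R)-3-[(triethylsilyl)oxy]-β,β-carotene | CC[Si](CC)(CC)O[C@@H]1CC(C)=C(/C=C/C(C)=C/C=C/C(C)=C/C=C/C=C(C)/C=C/C=C(C)/C=C/C2=C(C)CCCC2(C)C)C(C)(C)C1
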